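**Retrosynthetic overview**
- Eurycomalin A ⇒ its dimethyl ester; the double ester hydrolysis is the last step.
- C7–C7' biaryl bond ⇒ two molecules of the (S)-monomer methyl ester, joined by a proposed one-flask C7–H borylation/oxidative homocoupling (a formal dehydrodimerisation).
- Each dihydrofuran ring (C3–C3a and O1–C2 bonds, C2 stereocentre) ⇒ methyl 3-bromo-4-hydroxybenzoate + isoprene by asymmetric Heck/Tsuji–Trost heteroannulation.
- Ring order: the dihydrofuran ring is made first, on the monomer, and the biaryl bond last, so (S) + (S) can only give (S,S).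

Assumption: both stereocentres are S (as read from the SMILES), the biaryl axis has only two small ortho substituents and needs no control, and compounds 1, 2 and 4 are bought.

Step 1
Reactants: 1 methyl 3-bromo-4-hydroxybenzoate; 2 isoprene (2-methylbuta-1,3-diene)
Product: 3 methyl (S)-2-(prop-1-en-2-yl)-2,3-dihydrobenzofuran-5-carboxylate
Conditions: Pd2(dba)3·CHCl3 (2.5 mol%), ent-TY-Phos (10 mol%), PhONa (2 equiv), isoprene (4 equiv), CH2Cl2, 40 °C, sealed tube
Reagents that add atoms: none
Why: Asymmetric Heck/Tsuji–Trost heteroannulation (enantioselective Larock-type diene annulation of o-bromophenols): zerovalent palladium inserts into C–Br, the aryl group adds to the CH2 terminus of the less substituted C=C of isoprene to give a 2-methyl-π-allyl palladium, and the ortho phenoxide closes the five-membered ring at the internal allyl carbon on the face set by the chiral sulfinamide–monophosphine (ent-TY-Phos = the mirror image of the ligand that gives the (R)-2-isopropenyl series), which fixes C2 as S.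

Step 2
Reactants: 3 methyl (S)-2-(prop-1-en-2-yl)-2,3-dihydrobenzofuran-5-carboxylate (2 molecules); 4 bis(pinacolato)diboron
Product: 6 dimethyl (2S,2'S)-2,2'-di(prop-1-en-2-yl)-2,2',3,3'-tetrahydro-7,7'-bibenzofuran-5,5'-dicarboxylate, via C7 pinacol boronate 5 (not isolated)
Conditions: [Ir(OMe)(cod)]2 (1.5 mol%), 3,4,7,8-Me4-phen (3 mol%), B2pin2 (0.6 equiv), THF, 55 °C; then Pd(OAc)2 (5 mol%), 2 M aq. K2CO3, acetone, O2 (1 atm), 40 °C
Reagents that add atoms: none
Why: Proposed new method: a one-flask dehydrogenative C7–H/C7–H homodimerisation in which the sterically governed iridium tris(boryl) catalyst borylates the only arene C–H not flanked by a carbon substituent (C7, beside the tied-back ring oxygen, as at C4 of 1,3-benzodioxole; C6 is shielded by the ester, C4 by ester and CH2) and aerobic Pd catalysis (peroxo-palladium, two transmetalations, reductive elimination) then joins two aryl boronates; the closest known reactions are iridium-catalysed arene C–H borylation and Pd/O2 homocoupling of arylboronates, neither shown as a telescoped dimerisation on a 2-alkenyl-2,3-dihydrobenzofuran with a free 1,1-disubstituted alkene; no stereocentre is touched.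

Step 3
Reactants: 6 dimethyl (2S,2'S)-2,2'-di(prop-1-en-2-yl)-2,2',3,3'-tetrahydro-7,7'-bibenzofuran-5,5'-dicarboxylate
Product: 8 (2S,2'S)-2,2'-di(prop-1-en-2-yl)-2,2',3,3'-tetrahydro-7,7'-bibenzofuran-5,5'-dicarboxylic acid (eurycomalin A), via dilithium dicarboxylate 7 (not isolated)
Conditions: LiOH·H2O (6 equiv), THF/MeOH/H2O 3:1:1, 40 °C; then 1 M HCl, 0 °C, pH 3
Reagents that add atoms: lithium hydroxide, [Li+].[OH-]
Why: Ester saponification (acyl–oxygen cleavage by hydroxide) and cold protonation; the C2 stereocentres are not enolisable and the allylic aryl ether and isopropenyl groups tolerate aqueous base and brief dilute acid, so the (S,S) configuration is carried through.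

**Compound list**
1 | methyl 3-bromo-4-hydroxybenzoate | COC(=O)c1ccc(O)c(Br)c1 | starting material
2 | isoprene (2-methylbuta-1,3-diene) | C=CC(C)=C | starting material
3 | methyl (S)-2-(prop-1-en-2-yl)-2,3-dihydrobenzofuran-5-carboxylate | C=C(C)[C@@H]1Cc2cc(C(=O)OC)ccc2O1 | intermediate
4 | bis(pinacolato)diboron | CC1(C)OB(OC1(C)C)B1OC(C)(C)C(C)(C)O1 | starting material
5 | methyl (S)-2-(prop-1-en-2-yl)-7-(4,4,5,5-tetramethyl-1,3,2-dioxaborolan-2-yl)-2,3-dihydrobenzofuran-5-carboxylate | C=C(C)[C@@H]1Cc2cc(C(=O)OC)cc(B3OC(C)(C)C(C)(C)O3)c2O1 | intermediate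
6 | dimethyl (2S,2'S)-2,2'-di(prop-1-en-2-yl)-2,2',3,3'-tetrahydro-7,7'-bibenzofuran-5,5'-dicarboxylate | C=C(C)[C@@H]1Cc2cc(C(=O)OC)cc(-c3cc(C(=O)OC)cc4c3O[C@H](C(=C)C)C4)c2O1 | intermediate
7 | dilithium (2S,2'S)-2,2'-di(prop-1-en-2-yl)-2,2',3,3'-tetrahydro-7,7'-bibenzofuran-5,5'-dicarboxylate | C=C(C)[C@@H]1Cc2cc(C(=O)[O-])cc(-c3cc(C(=O)[O-])cc4c3O[C@H](C(=C)C)C4)c2O1.[Li+].[Li+] | intermediate
8 | eurycomalin A, (2S,2'S)-2,2'-di(prop-1-en-2-yl)-2,2',3,3'-tetrahydro-7,7'-bibenzofuran-5,5'-dicarboxylic acid | C=C(C)[C@@H]1Cc2cc(C(=O)O)cc(-c3cc(C(=O)O)cc4c3O[C@H](C(=C)C)C4)c2O1 | target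

**Total step count:** 3. **Longest linear sequence:** 3 (1 → 3 → 6 → 8).

**Steps most likely to fail**

Step 2 (the proposed new step). The isopropenyl group may react with the iridium boryl/hydride species (hydroboration, vinylic borylation, or double-bond migration into the enol-ether position, which would erase C2). Some C6 borylation, or protodeboronation and phenol formation in the aerobic stage, are also possible. The fallback uses known reactions only, sets out from 1 and comes back at 6. It places the coupling handle before the alkene exists. Compound 1 is chlorinated ortho to the hydroxyl (NCS, cat. TsOH, MeCN, 50 °C) to give methyl 3-bromo-5-chloro-4-hydroxybenzoate F1. The heteroannulation of step 1 with 2 then takes place at C–Br and leaves C–Cl, giving methyl (S)-7-chloro-2-(prop-1-en-2-yl)-2,3-dihydrobenzofuran-5-carboxylate F2. A one-pot Miyaura borylation/Suzuki homocoupling of F2 (Pd(OAc)2, XPhos, 0.55 equiv of 4, K3PO4, dioxane/H2O, 60–80 °C), in which half of F2 passes through boronate 5, gives 6.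

Step 1. The ester-bearing phenol may give lower enantioselectivity or some 2-methyl-2-vinyl regioisomer. Compound 3 should be at 99% ee or better before step 2, because any (R)-3 ends up mostly as the meso dimer, which would have to be removed from 6. The fallback sets out from 1 and comes back at 3, and replaces catalyst control by resolution. A Larock-type heteroannulation of 1 with 2 without a chiral ligand (Pd(OAc)2, dppf, K2CO3, DMF, 100 °C) gives racemic methyl 2-(prop-1-en-2-yl)-2,3-dihydrobenzofuran-5-carboxylate F3. Preparative SFC on a chiral stationary phase then delivers 3; the (S) assignment is checked by optical rotation after hydrolysis to the known monomer acid.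

Step 3. The half-hydrolysed salt may precipitate and stall the reaction, or the allylic ether may suffer on acidification. The fallback sets out from 6 and comes back at 7, and cleaves the alkyl–oxygen bond instead of the acyl–oxygen bond. LiI (6 equiv) in refluxing EtOAc attacks the O-methyl groups by SN2 and gives the dilithium salt 7 directly, which is protonated to 8 with cold 10% citric acid. No compound outside the list is made (F0).

**Further compounds**
F1 | step 2 | methyl 3-bromo-5-chloro-4-hydroxybenzoate | COC(=O)c1cc(Cl)c(O)c(Br)c1
F2 | step 2 | methyl (S)-7-chloro-2-(prop-1-en-2-yl)-2,3-dihydrobenzofuran-5-carboxylate | C=C(C)[C@@H]1Cc2cc(C(=O)OC)cc(Cl)c2O1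
F3 | step 1 | racemic methyl 2-(prop-1-en-2-yl)-2,3-dihydrobenzofuran-5-carboxylate | C=C(C)C1Cc2cc(C(=O)OC)ccc2O1
F0 | step 3 | none | none
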